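Target numbering: C1 = carboxyl carbon, C2 = its CH2, ring = O1–O2–C3–C4–C5–C6 (O2 on C3, O1 on C6). The cuts, in retrosynthetic order, are C3–OH to C3–OMe, the C1 acid to a silyl-protected CH2OH, C4–H/C5–H to a C4=C5 alkene, C4=C5 itself, O2–C3, C6–O1 (epoxide opening), and one C–C bond of the (CH2)8 spacer.
Enabling feature: of the six bonds of the 1,2-dioxane ring only C4–C5 joins two carbons free of oxygen. C3 and C6 are both fully substituted, so the O1–O2 bridge can sit in an open-chain bis-allylic peroxide with no C–H next to oxygen, and the ring can be closed last by metathesis of a C6 vinyl group with a C3 isopropenyl group.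
Forward order: fragment 1 (a 2-methoxydiene silyl ether) comes from methacryloyl chloride. Fragment 2 (a tertiary allylic hydroperoxide) comes from (R)-citronellal by alkyne formation, Grignard chain extension, carboalumination, epoxidation, perhydrolysis, glycol cleavage and methylenation.
The two fragments are joined at O2–C3. The only ring is then closed, followed by alkene reduction, oxidation of C1 and ketal hydrolysis.
Stereochemistry: the side-chain centre comes from citronellal. C6 comes from Sharpless epoxidation (D-(−)-tartrate) followed by invertive opening with H2O2. C4 comes from diimide attack on the open face of the (3R)-dihydrodioxine. C3 is set last by anomeric, thermodynamic control.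
Key step: step 17

Remark: equilibration fixes C3 relative to C4 but cannot fix C4 relative to C6, because an axial CH3 and an axial CH2R at C6 cost nearly the same. C4 is therefore set kinetically (step 19), and C3 is assumed to be configurationally labile in the final hemiperoxyketal.

Step 1
Reactants: 1 methacryloyl chloride; 2 potassium methyl malonate
Product: 4 methyl 4-methyl-3-oxopent-4-enoate, via acylmalonic half ester 3 (not isolated)
Conditions: MgCl2, Et3N, MeCN, BHT (trace), 0 °C → rt; then 1 M HCl
Reagents that add atoms: none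
Why: C-Acylation of the magnesium enolate of a malonic half ester followed by loss of CO2 from 3 on acidification (decarboxylative Claisen condensation) is a standard route from acid chlorides to β-keto esters, and the product stays masked as its magnesium chelate until work-up, which limits Michael self-addition.

Step 2
Reactants: 4 methyl 4-methyl-3-oxopent-4-enoate
Product: 5 methyl (2E)-3-methoxy-4-methylpenta-2,4-dienoate
Conditions: HC(OMe)3, TsOH·H2O (cat.), MeOH, rt
Reagents that add atoms: trimethyl orthoformate, COC(OC)OC
Why: Acid-catalysed enol etherification of a β-keto ester with an orthoformate (ketalisation, then loss of methanol) should stop at the conjugated (E)-3-methoxy dienoate, whose alkene geometry is irrelevant because C3 returns to sp3 in step 16.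

Step 3
Reactants: 5 methyl (2E)-3-methoxy-4-methylpenta-2,4-dienoate
Product: 6 (2E)-3-methoxy-4-methylpenta-2,4-dien-1-ol
Conditions: i-Bu2AlH (2.2 equiv), CH2Cl2, −78 °C; aq. potassium sodium tartrate
Reagents that add atoms: none
Why: DIBAL-H 1,2-reduction of an α,β-unsaturated ester gives the allylic alcohol without touching the enol ether, and the neutral tartrate work-up avoids acid hydrolysis of the 3-methoxy allylic alcohol.

Step 4
Reactants: 6 (2E)-3-methoxy-4-methylpenta-2,4-dien-1-ol
Product: 7 tert-butyl{[(2E)-3-methoxy-4-methylpenta-2,4-dien-1-yl]oxy}diphenylsilane (fragment 1)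
Conditions: t-BuPh2SiCl, imidazole, CH2Cl2, 0 °C → rt
Reagents that add atoms: tert-butyl(chloro)diphenylsilane, CC(C)(C)[Si](Cl)(c1ccccc1)c1ccccc1
Why: Routine silyl ether formation; carrying C1 at the protected alcohol level takes away the push–pull stabilisation that makes ester 5 a poor partner for hydroperoxides, leaves an electron-rich 2-methoxy-1,3-diene that is protonated easily at C2, and the TBDPS group withstands the weak acids of steps 16 and 18.

Step 5
Reactants: 8 (R)-citronellal
Product: 9 (4R)-4,8-dimethylnon-7-en-1-yne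
Conditions: MeC(O)C(N2)P(O)(OMe)2, K2CO3, MeOH, 0 °C → rt
Reagents that add atoms: dimethyl (1-diazo-2-oxopropyl)phosphonate, CC(=O)C(=[N+]=[N-])P(=O)(OC)OC
Why: Ohira–Bestmann alkyne synthesis (Seyferth–Gilbert homologation under carbonate conditions) turns the aldehyde carbon, the future C6, into the internal alkyne carbon without risk to the β-stereocentre, which is taken unchanged from citronellal.

Step 6
Reactants: 9 (4R)-4,8-dimethylnon-7-en-1-yne
Product: 11 (4R)-4-methylhept-6-yn-1-ol, via ynal 10 (not isolated)
Conditions: O3, CH2Cl2–MeOH, −78 °C (Sudan Red 7B end point); then NaBH4, −78 °C → rt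
Reagents that add atoms: ozone, [O-][O+]=O
Why: Chemoselective ozonolysis with reductive work-up: ozone consumes the electron-rich trisubstituted alkene much faster than the terminal alkyne, the dye marks the end point, and NaBH4 reduces aldehyde 10 in the same flask.

Step 7
Reactants: 11 (4R)-4-methylhept-6-yn-1-ol
Product: 12 (4R)-4-methylhept-6-yn-1-yl 4-methylbenzenesulfonate
Conditions: TsCl, Et3N, DMAP (cat.), CH2Cl2, 0 °C
Reagents that add atoms: 4-toluenesulfonyl chloride, Cc1ccc(cc1)S(=O)(=O)Cl
Why: Standard tosylation of a primary alcohol supplies the leaving group for the alkyl–alkyl coupling.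

Step 8
Reactants: 12 (4R)-4-methylhept-6-yn-1-yl 4-methylbenzenesulfonate; 13 (5-bromopentyl)benzene
Product: 15 [(9R)-9-methyldodec-11-yn-1-yl]benzene, via 5-phenylpentylmagnesium bromide 14 (not isolated)
Conditions: 13 (2.5 equiv), Mg, THF; then 12, Li2CuCl4 (5 mol %), THF, −30 °C → rt; aq. NH4Cl
Reagents that add atoms: none
Why: Copper-catalysed cross-coupling of an alkyl Grignard reagent with a primary tosylate (Kochi-type coupling with Li2CuCl4) joins the three-carbon and five-carbon parts of the (CH2)8 spacer; the first equivalent of 14 is spent on the acetylenic C–H, which the NH4Cl quench restores, and the alkynyl ligand is not transferred from copper.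

Step 9
Reactants: 15 [(9R)-9-methyldodec-11-yn-1-yl]benzene
Product: 18 (2E,5R)-3,5-dimethyl-13-phenyltridec-2-en-1-ol, via alkenyldimethylalane 16 (not isolated), via lithium alkenylalanate 17 (not isolated)
Conditions: AlMe3, Cp2ZrCl2 (20 mol %), CH2Cl2, 0 °C → rt; evaporation; n-BuLi, hexane–THF, −30 °C; (CH2O)n, rt
Reagents that add atoms: trimethylaluminium, C[Al](C)C; paraformaldehyde (as formaldehyde), C=O
Why: Negishi zirconium-catalysed carboalumination adds CH3 and Al syn across the terminal alkyne with the methyl group on the internal carbon, and hydroxymethylation of alanate 17 with formaldehyde proceeds with retention, which fixes the (E)-trisubstituted allylic alcohol needed for the epoxidation.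

Step 10
Reactants: 18 (2E,5R)-3,5-dimethyl-13-phenyltridec-2-en-1-ol
Product: 19 {(2R,3R)-3-methyl-3-[(2R)-2-methyl-10-phenyldecyl]oxiran-2-yl}methanol
Conditions: Ti(OiPr)4 (10 mol %), D-(−)-diethyl tartrate (12 mol %), t-BuOOH, 4 Å MS, CH2Cl2, −20 °C
Reagents that add atoms: tert-butyl hydroperoxide, CC(C)(C)OO
Why: Sharpless asymmetric epoxidation: with D-(−)-diethyl tartrate an (E)-3-methyl-2-alken-1-ol is oxidised on the face that gives the (2R,3R)-epoxide (the sense known for geraniol-type substrates), reagent control overriding the remote side-chain methyl centre.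

Step 11
Reactants: 19 {(2R,3R)-3-methyl-3-[(2R)-2-methyl-10-phenyldecyl]oxiran-2-yl}methanol
Product: 20 (2R,3S,5R)-3-hydroperoxy-3,5-dimethyl-13-phenyltridecane-1,2-diol
Conditions: anhydrous H2O2 in Et2O (10 equiv), H3PMo12O40 (2 mol %), 0 °C → rt
Reagents that add atoms: hydrogen peroxide, OO
Why: Acid-catalysed perhydrolysis of an epoxide (H3PMo12O40 with anhydrous H2O2): the activated oxirane is opened at the tertiary carbon, which carries most of the developing positive charge and is remote from the inductively deactivating CH2OH, by backside attack, so the future C6 is set with inversion as the (S)-hydroperoxide.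

Step 12
Reactants: 20 (2R,3S,5R)-3-hydroperoxy-3,5-dimethyl-13-phenyltridecane-1,2-diol
Product: 21 (2R,3S,5R)-3-[(2-methoxypropan-2-yl)peroxy]-3,5-dimethyl-13-phenyltridecane-1,2-diol
Conditions: CH2=C(OMe)CH3 (1.05 equiv), PPTS (cat.), CH2Cl2, −20 °C; Et3N quench
Reagents that add atoms: 2-methoxypropene, COC(C)=C
Why: Acid-catalysed addition of a hydroperoxide to an enol ether (monoperoxyketal protection): the more nucleophilic OOH group should take up the single equivalent of 2-methoxypropene ahead of the diol at low temperature, and the early amine quench prevents closure with the neighbouring hydroxyl to a 1,2,4-trioxane, the reaction that forbids direct union of 20 with 7.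

Step 13
Reactants: 21 (2R,3S,5R)-3-[(2-methoxypropan-2-yl)peroxy]-3,5-dimethyl-13-phenyltridecane-1,2-diol
Product: 22 (2S,4R)-2-[(2-methoxypropan-2-yl)peroxy]-2,4-dimethyl-12-phenyldodecanal
Conditions: NaIO4, NaHCO3, THF–H2O, 0 °C
Reagents that add atoms: none
Why: Malaprade glycol cleavage in buffered medium removes the terminal CH2OH carbon as formaldehyde and turns the carbinol carbon into the aldehyde that will become C5, while the peroxyketal is inert to periodate and the adjacent quaternary centre cannot epimerise.

Step 14
Reactants: 22 (2S,4R)-2-[(2-methoxypropan-2-yl)peroxy]-2,4-dimethyl-12-phenyldodecanal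
Product: 23 (3S,5R)-3-[(2-methoxypropan-2-yl)peroxy]-3,5-dimethyl-13-phenyltridec-1-ene
Conditions: Ph3PCH3Br, KOtBu, THF, 0 °C; then 22, −78 °C → 0 °C
Reagents that add atoms: methyltriphenylphosphonium bromide, [Br-].C[P+](c1ccccc1)(c1ccccc1)c1ccccc1
Why: Wittig methylenation of a peroxyketal-protected α-peroxy aldehyde, an established olefination class, should proceed through the oxaphosphetane without harm to the O–O bond because the α-carbon is quaternary and offers no proton for enolisation or Kornblum–DeLaMare cleavage.

Step 15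
Reactants: 23 (3S,5R)-3-[(2-methoxypropan-2-yl)peroxy]-3,5-dimethyl-13-phenyltridec-1-ene
Product: 24 (3S,5R)-3-hydroperoxy-3,5-dimethyl-13-phenyltridec-1-ene (fragment 2)
Conditions: AcOH–THF–H2O, BHT (trace), rt; used at once
Reagents that add atoms: none
Why: Mild aqueous acetic acid hydrolyses the acetone-derived peroxyketal (standard release of a hydroperoxide) without ionising the tertiary allylic C–O bond, and BHT with immediate use suppresses the radical allylic (Schenck) rearrangement.

Step 16
Reactants: 24 (3S,5R)-3-hydroperoxy-3,5-dimethyl-13-phenyltridec-1-ene; 7 tert-butyl{[(2E)-3-methoxy-4-methylpenta-2,4-dien-1-yl]oxy}diphenylsilane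
Product: 25 tert-butyl{[3-{[(3S,5R)-3,5-dimethyl-13-phenyltridec-1-en-3-yl]peroxy}-3-methoxy-4-methylpent-4-en-1-yl]oxy}diphenylsilane (both C3 epimers)
Conditions: PPTS (cat.), 4 Å MS, CH2Cl2, 0 °C; Et3N quench; Et3N-deactivated SiO2
Reagents that add atoms: none
Why: Same reaction type as step 12 (acid-catalysed peroxyketalisation of an enol ether): PPTS protonates diene 7 at C2, the allyl-stabilised oxocarbenium ion is captured at C3 by the only nucleophile present, and O2–C3 forms without facial bias, so both C3 epimers are expected.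

Step 17
Reactants: 25 tert-butyl{[3-{[(3S,5R)-3,5-dimethyl-13-phenyltridec-1-en-3-yl]peroxy}-3-methoxy-4-methylpent-4-en-1-yl]oxy}diphenylsilane (both C3 epimers)
Product: 26 tert-butyl(2-{(6S)-3-methoxy-4,6-dimethyl-6-[(2R)-2-methyl-10-phenyldecyl]-3,6-dihydro-1,2-dioxin-3-yl}ethoxy)diphenylsilane (both C3 epimers)
Conditions: second-generation Hoveyda–Grubbs catalyst RuCl2(H2IMes)(=CH-C6H4-2-OiPr) (10 mol %, two portions), 1,4-benzoquinone (cat.), toluene (high dilution), 50 °C, Ar sparge
Reagents that add atoms: none
Why: The isopropoxybenzylidene is exchanged for the less hindered, monosubstituted C6 vinyl group, the C5 alkylidene so formed adds across the C3 isopropenyl group to a ruthenacyclobutane, and cycloreversion releases the C4=C5 alkene and a ruthenium methylidene that carries the chain with loss of ethene (Chauvin mechanism). The closest known reaction type is ring-closing metathesis of dienes whose tether holds a dialkyl peroxide, together with closures to trisubstituted cyclohexenes next to quaternary carbons. The single ring formed, the 3,6-dihydro-1,2-dioxine, closes as a six-membered ring by alkene C–C bond formation across the preformed C3–O2–O1–C6 link, so no C–O or O–O bond is made or broken. No stereocentre is created: C6 and the side-chain centre are spectators and both C3 epimers of 25 should cyclise to the two epimers of 26. The step needs cyclisation to be faster than oligomerisation and faster than O–O cleavage by divalent ruthenium or by phosphine; the geminal substitution at C3 and C6 and the gauche C–O–O–C geometry hold the two alkenes close, the catalyst carries no phosphine, neither peroxide carbon bears a hydrogen that could start a Kornblum–DeLaMare fragmentation, and dilution with an argon sparge removes ethene. Benzoquinone is added to intercept ruthenium hydrides that would isomerise the allylic peroxide.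

Step 18
Reactants: 26 tert-butyl(2-{(6S)-3-methoxy-4,6-dimethyl-6-[(2R)-2-methyl-10-phenyldecyl]-3,6-dihydro-1,2-dioxin-3-yl}ethoxy)diphenylsilane (both C3 epimers)
Product: 27 tert-butyl(2-{(3R,6S)-3-methoxy-4,6-dimethyl-6-[(2R)-2-methyl-10-phenyldecyl]-3,6-dihydro-1,2-dioxin-3-yl}ethoxy)diphenylsilane
Conditions: chromatographic separation (Et3N-deactivated SiO2); (3S) epimer: PPTS (cat.), MeOH, rt, then renewed separation (repeated)
Reagents that add atoms: methanol, CO
Why: Acid-catalysed anomerisation of a 3-alkoxy-3,6-dihydro-1,2-dioxine (ketal exchange with methanol through the ring peroxycarbenium ion, degenerate in constitution) interconverts the C3 epimers, so repeated separation should funnel the material into the (3R) epimer, in which OMe and the C6 methyl share one face and the two long chains share the other.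

Step 19
Reactants: 27 tert-butyl(2-{(3R,6S)-3-methoxy-4,6-dimethyl-6-[(2R)-2-methyl-10-phenyldecyl]-3,6-dihydro-1,2-dioxin-3-yl}ethoxy)diphenylsilane
Product: 28 tert-butyl(2-{(3R,4R,6S)-3-methoxy-4,6-dimethyl-6-[(2R)-2-methyl-10-phenyldecyl]-1,2-dioxan-3-yl}ethoxy)diphenylsilane
Conditions: 2-O2NC6H4SO2NHNH2 (large excess, in portions), Et3N, CH2Cl2, rt; resubmission until the alkene is consumed
Reagents that add atoms: none
Why: Diimide reduction, the standard metal-free way to saturate an alkene beside an O–O bond, transfers two hydrogens in a concerted syn fashion to the face of 27 that bears only OMe and CH3, which sets C4 as R with its methyl group cis to both chains, while the amine-buffered aprotic medium excludes anomerisation at C3 during the slow reaction.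

Step 20
Reactants: 28 tert-butyl(2-{(3R,4R,6S)-3-methoxy-4,6-dimethyl-6-[(2R)-2-methyl-10-phenyldecyl]-1,2-dioxan-3-yl}ethoxy)diphenylsilane
Product: 29 2-{(3R,4R,6S)-3-methoxy-4,6-dimethyl-6-[(2R)-2-methyl-10-phenyldecyl]-1,2-dioxan-3-yl}ethanol
Conditions: Bu4NF, AcOH, THF, 0 °C → rt
Reagents that add atoms: none
Why: Fluoride cleavage of a silyl ether, buffered with acetic acid, is compatible with the dialkyl peroxide and the peroxyketal because C2 carries no acidifying group at this oxidation level.

Step 21
Reactants: 29 2-{(3R,4R,6S)-3-methoxy-4,6-dimethyl-6-[(2R)-2-methyl-10-phenyldecyl]-1,2-dioxan-3-yl}ethanol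
Product: 31 2-{(3R,4R,6S)-3-methoxy-4,6-dimethyl-6-[(2R)-2-methyl-10-phenyldecyl]-1,2-dioxan-3-yl}acetic acid, via aldehyde 30 (not isolated)
Conditions: TEMPO (cat.), PhI(OAc)2 (2.2 equiv), MeCN–pH 7 phosphate buffer, rt
Reagents that add atoms: water, O
Why: TEMPO/PhI(OAc)2 oxidation of a primary alcohol to the acid by way of aldehyde 30 and its hydrate uses an oxidant to which peroxides are inert and avoids every basic step on a β-peroxy carbonyl compound, so retro-Michael opening of the ring is not an issue.

Step 22
Reactants: 31 2-{(3R,4R,6S)-3-methoxy-4,6-dimethyl-6-[(2R)-2-methyl-10-phenyldecyl]-1,2-dioxan-3-yl}acetic acid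
Product: 33 2-{(3S,4R,6S)-3-hydroxy-4,6-dimethyl-6-[(2R)-2-methyl-10-phenyldecyl]-1,2-dioxan-3-yl}acetic acid (target), via hydroperoxy keto acid 32 (not isolated)
Conditions: 0.5 M aq. HCl–MeCN, 0 °C → rt, short contact time
Reagents that add atoms: water, O
Why: Specific-acid-catalysed hydrolysis of the peroxyketal gives the hemiperoxyketal, and ring–chain tautomerism through 32 lets C3 settle under thermodynamic control with OH axial (anomeric effect) and the acetic acid arm and C4 methyl equatorial, that is as S, while the short, cold treatment should leave C4 (the keto acid enolises towards C2) and the carboxyl group (no decarboxylation) untouched.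

Compound list
1 | methacryloyl chloride | C=C(C)C(Cl)=O | starting material
2 | potassium methyl malonate | [K+].COC(=O)CC(=O)[O-] | starting material
3 | 2-(methoxycarbonyl)-4-methyl-3-oxopent-4-enoic acid (acylmalonic half ester) | C=C(C)C(=O)C(C(=O)O)C(=O)OC | intermediate
4 | methyl 4-methyl-3-oxopent-4-enoate | C=C(C)C(=O)CC(=O)OC | intermediate
5 | methyl (2E)-3-methoxy-4-methylpenta-2,4-dienoate | COC(=O)/C=C(/OC)C(C)=C | intermediate
6 | (2E)-3-methoxy-4-methylpenta-2,4-dien-1-ol | OC/C=C(/OC)C(C)=C | intermediate
7 | tert-butyl{[(2E)-3-methoxy-4-methylpenta-2,4-dien-1-yl]oxy}diphenylsilane | CC(C)(C)[Si](c1ccccc1)(c1ccccc1)OC/C=C(/OC)C(C)=C | intermediate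
8 | (R)-citronellal | C[C@H](CCC=C(C)C)CC=O | starting material
9 | (4R)-4,8-dimethylnon-7-en-1-yne | C[C@H](CCC=C(C)C)CC#C | intermediate
10 | (4R)-4-methylhept-6-ynal | C[C@H](CCC=O)CC#C | intermediate
11 | (4R)-4-methylhept-6-yn-1-ol | C[C@H](CCCO)CC#C | intermediate
12 | (4R)-4-methylhept-6-yn-1-yl 4-methylbenzenesulfonate | C[C@H](CCCOS(=O)(=O)c1ccc(C)cc1)CC#C | intermediate
13 | (5-bromopentyl)benzene | BrCCCCCc1ccccc1 | starting material
14 | 5-phenylpentylmagnesium bromide | Br[Mg]CCCCCc1ccccc1 | intermediate
15 | [(9R)-9-methyldodec-11-yn-1-yl]benzene | C[C@H](CCCCCCCCc1ccccc1)CC#C | intermediate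
16 | [(1E,4R)-2,4-dimethyl-12-phenyldodec-1-en-1-yl]dimethylalane | C[C@H](CCCCCCCCc1ccccc1)C/C(C)=C/[Al](C)C | intermediate
17 | lithium butyl[(1E,4R)-2,4-dimethyl-12-phenyldodec-1-en-1-yl]dimethylalanate | [Li+].C[C@H](CCCCCCCCc1ccccc1)C/C(C)=C/[Al-](C)(C)CCCC | intermediate
18 | (2E,5R)-3,5-dimethyl-13-phenyltridec-2-en-1-ol | C[C@H](CCCCCCCCc1ccccc1)C/C(C)=C/CO | intermediate
19 | {(2R,3R)-3-methyl-3-[(2R)-2-methyl-10-phenyldecyl]oxiran-2-yl}methanol | C[C@H](CCCCCCCCc1ccccc1)C[C@@]1(C)O[C@@H]1CO | intermediate
20 | (2R,3S,5R)-3-hydroperoxy-3,5-dimethyl-13-phenyltridecane-1,2-diol | C[C@H](CCCCCCCCc1ccccc1)C[C@](C)(OO)[C@H](O)CO | intermediate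
21 | (2R,3S,5R)-3-[(2-methoxypropan-2-yl)peroxy]-3,5-dimethyl-13-phenyltridecane-1,2-diol | C[C@H](CCCCCCCCc1ccccc1)C[C@](C)(OOC(C)(C)OC)[C@H](O)CO | intermediate
22 | (2S,4R)-2-[(2-methoxypropan-2-yl)peroxy]-2,4-dimethyl-12-phenyldodecanal | C[C@H](CCCCCCCCc1ccccc1)C[C@](C)(OOC(C)(C)OC)C=O | intermediate
23 | (3S,5R)-3-[(2-methoxypropan-2-yl)peroxy]-3,5-dimethyl-13-phenyltridec-1-ene | C[C@H](CCCCCCCCc1ccccc1)C[C@](C)(OOC(C)(C)OC)C=C | intermediate
24 | (3S,5R)-3-hydroperoxy-3,5-dimethyl-13-phenyltridec-1-ene | C[C@H](CCCCCCCCc1ccccc1)C[C@](C)(OO)C=C | intermediate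
25 | tert-butyl{[3-{[(3S,5R)-3,5-dimethyl-13-phenyltridec-1-en-3-yl]peroxy}-3-methoxy-4-methylpent-4-en-1-yl]oxy}diphenylsilane, both C3 epimers | C[C@H](CCCCCCCCc1ccccc1)C[C@@](C)(C=C)OOC(OC)(CCO[Si](c1ccccc1)(c1ccccc1)C(C)(C)C)C(C)=C | intermediate
26 | tert-butyl(2-{(6S)-3-methoxy-4,6-dimethyl-6-[(2R)-2-methyl-10-phenyldecyl]-3,6-dihydro-1,2-dioxin-3-yl}ethoxy)diphenylsilane, both C3 epimers | C[C@H](CCCCCCCCc1ccccc1)C[C@@]1(C)C=C(C)C(OC)(CCO[Si](c2ccccc2)(c2ccccc2)C(C)(C)C)OO1 | intermediate
27 | tert-butyl(2-{(3R,6S)-3-methoxy-4,6-dimethyl-6-[(2R)-2-methyl-10-phenyldecyl]-3,6-dihydro-1,2-dioxin-3-yl}ethoxy)diphenylsilane | C[C@H](CCCCCCCCc1ccccc1)C[C@@]1(C)C=C(C)[C@@](OC)(CCO[Si](c2ccccc2)(c2ccccc2)C(C)(C)C)OO1 | intermediate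
28 | tert-butyl(2-{(3R,4R,6S)-3-methoxy-4,6-dimethyl-6-[(2R)-2-methyl-10-phenyldecyl]-1,2-dioxan-3-yl}ethoxy)diphenylsilane | C[C@H](CCCCCCCCc1ccccc1)C[C@@]1(C)C[C@@H](C)[C@@](OC)(CCO[Si](c2ccccc2)(c2ccccc2)C(C)(C)C)OO1 | intermediate
29 | 2-{(3R,4R,6S)-3-methoxy-4,6-dimethyl-6-[(2R)-2-methyl-10-phenyldecyl]-1,2-dioxan-3-yl}ethanol | C[C@H](CCCCCCCCc1ccccc1)C[C@@]1(C)C[C@@H](C)[C@@](OC)(CCO)OO1 | intermediate
30 | 2-{(3R,4R,6S)-3-methoxy-4,6-dimethyl-6-[(2R)-2-methyl-10-phenyldecyl]-1,2-dioxan-3-yl}acetaldehyde | C[C@H](CCCCCCCCc1ccccc1)C[C@@]1(C)C[C@@H](C)[C@@](OC)(CC=O)OO1 | intermediate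
31 | 2-{(3R,4R,6S)-3-methoxy-4,6-dimethyl-6-[(2R)-2-methyl-10-phenyldecyl]-1,2-dioxan-3-yl}acetic acid | C[C@H](CCCCCCCCc1ccccc1)C[C@@]1(C)C[C@@H](C)[C@@](OC)(CC(=O)O)OO1 | intermediate
32 | (4R,6S,8R)-6-hydroperoxy-4,6,8-trimethyl-3-oxo-16-phenylhexadecanoic acid | C[C@H](CCCCCCCCc1ccccc1)C[C@](C)(OO)C[C@@H](C)C(=O)CC(=O)O | intermediate
33 | 2-{(3S,4R,6S)-3-hydroxy-4,6-dimethyl-6-[(2R)-2-methyl-10-phenyldecyl]-1,2-dioxan-3-yl}acetic acid | C[C@H](CCCCCCCCc1ccccc1)C[C@@]1(C)C[C@@H](C)[C@](O)(CC(=O)O)OO1 | target

Total step count: 22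
Longest linear sequence: 18 steps (steps 5–22, from (R)-citronellal 8)

Steps most likely to fail

1. Step 17.
   - Risk: slow initiation at the neopentyl-type C6 vinyl group and slow closure onto the hindered isopropenyl group may let catalyst decay and ruthenium-induced O–O cleavage win over ring closure.
   - Fallback: relay ring-closing metathesis, from 22 back to 26. Wittig reaction of 22 with the ylide from (hex-5-en-1-yl)triphenylphosphonium bromide and KN(SiMe3)2 would give the relay peroxyketal F1. Aqueous acetic acid would give the relay hydroperoxide F2, and PPTS-catalysed addition to 7 would give the relay triene F3. The same catalyst then loads on the unhindered terminal alkene, expels cyclopentene and is thereby placed on C5 without having to initiate at the hindered site. Closure onto the isopropenyl group then gives 26.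

2. Step 19.
   - Risk: hydrogen transfer from diimide to a trisubstituted alkene between two quaternary carbons may be too slow relative to diimide disproportionation, and discrimination between the two faces may be incomplete.
   - Fallback: heterogeneous catalytic hydrogenation in place of pericyclic hydrogen transfer, from 27 back to 28, using H2 (1 atm) over PtO2 in EtOAc at 0 °C and stopped after one equivalent. Adsorption should take place on the same open face. The O–O bond, buried between two fully substituted carbons, should be hydrogenolysed more slowly than the alkene is saturated. No new compound arises (F0).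

3. Step 16.
   - Risk: the acid-catalysed addition is reversible and the hindered partners may combine slowly. Loss of methanol or hydroperoxide from the allylic peroxyketal, capture at the vinylogous terminus of the cation, ionisation of the allylic silyl ether and Hock-type fragmentation of the hydroperoxide may therefore compete.
   - Fallback: aprotic Lewis-acid transketalisation (Noyori-type), from 24 and 7 back to 25. Et3SiCl/Et3N would turn 24 into the triethylsilyl peroxide F4, and PPTS in methanol would turn 7 into the dimethyl ketal F5. Me3SiOTf (cat.) in CH2Cl2 at −78 °C would join the two with irreversible loss of the silyl methyl ether.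

Further compounds
F1 | step 17 | relay peroxyketal (6Z,8S,10R)-8-[(2-methoxypropan-2-yl)peroxy]-8,10-dimethyl-18-phenyloctadeca-1,6-diene | C[C@H](CCCCCCCCc1ccccc1)C[C@](C)(OOC(C)(C)OC)/C=C\CCCC=C
F2 | step 17 | relay hydroperoxide (6Z,8S,10R)-8-hydroperoxy-8,10-dimethyl-18-phenyloctadeca-1,6-diene | C[C@H](CCCCCCCCc1ccccc1)C[C@](C)(OO)/C=C\CCCC=C
F3 | step 17 | relay triene tert-butyl{[3-{[(6Z,8S,10R)-8,10-dimethyl-18-phenyloctadeca-1,6-dien-8-yl]peroxy}-3-methoxy-4-methylpent-4-en-1-yl]oxy}diphenylsilane, both C3 epimers | C[C@H](CCCCCCCCc1ccccc1)C[C@@](C)(/C=C\CCCC=C)OOC(OC)(CCO[Si](c1ccccc1)(c1ccccc1)C(C)(C)C)C(C)=C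
F0 | step 19 | none | none
F4 | step 16 | triethylsilyl peroxide triethyl{[(3S,5R)-3,5-dimethyl-13-phenyltridec-1-en-3-yl]peroxy}silane | C[C@H](CCCCCCCCc1ccccc1)C[C@](C)(OO[Si](CC)(CC)CC)C=C
F5 | step 16 | dimethyl ketal tert-butyl[(3,3-dimethoxy-4-methylpent-4-en-1-yl)oxy]diphenylsilane | C=C(C)C(OC)(OC)CCO[Si](c1ccccc1)(c1ccccc1)C(C)(C)C
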